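The earlier runs and the new flask were generated by integration for an exercise; scatter was added.

The ratio of the charges in the elm and oak runs, 1.57, is close to the ratio of the percentages of starting material lost by 40.0 min taken the other way round, oak over elm, 1.61.

| setting | oak | elm | Wednesday's | Sunday's | Tuesday's |
|---|---|---|---|---|---|
| starting material | 1.4 M | 2.2 M | 1.0 M | 1.0 M | 1.0 M |
| gas | 89 mM (held) | 89 mM (held) | 89 mM (held) | 89 mM (held) | 89 mM (held) |
| remark | run made earlier | run made earlier |  |  |  |
| time |  |  | 40 min | 80 min | 160 min |

| run | time / min | target / % | starting material / % | isomer of the product / % | second isomer / % |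
|---|---|---|---|---|---|
| oak | 2.00 | 3.0 | 99.9 | 0 | 0 |
| oak | 6.00 | 2.0 | 98.2 | 0.6 | 2.0 |
| oak | 12.0 | 0 | 98.2 | 0.1 | 1.3 |
| oak | 15.0 | 0.2 | 95.7 | 0.2 | 2.6 |
| oak | 25.0 | 2.0 | 93.6 | 0.4 | 5.5 |
| oak | 30.0 | 3.0 | 91.0 | 0 | 5.7 |
| oak | 40.0 | 2.2 | 89.2 | 1.7 | 9.5 |
| elm | 6.00 | 0 | 98.8 | 1.1 | 0.9 |
| elm | 12.0 | 0 | 98.9 | 2.1 | 3.1 |
| elm | 15.0 | 0.1 | 97.8 | 0 | 3.0 |
| elm | 25.0 | 1.8 | 94.4 | 0 | 3.9 |
| elm | 30.0 | 2.4 | 94.2 | 0.4 | 4.0 |
| elm | 40.0 | 1.5 | 93.3 | 0 | 5.2 |

(each reading ± 1 percentage point)

- at the start none of the gas is in solution
- a reading or a percentage of target counts all its forms, free or not

- which of these there is most of at the end, counted by the starting material in it, Wednesday's (target / starting material / isomer of the product / second isomer)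
- which of these there is most of at the end, counted by the starting material in it, Sunday's (target / starting material / isomer of the product / second isomer)
- which of these there is most of at the end, counted by the starting material in it, Tuesday's (target / starting material / isomer of the product / second isomer)
- final amount of the leader among these, as a percentage of the starting material charged, in Wednesday's
- final amount of the leader among these, as a percentage of the starting material charged, in Sunday's
- final amount of the leader among these, as a percentage of the starting material charged, in Tuesday's

So, as readings go, the two runs lose the same concentration, 0.151 M in oak and 0.147 M in elm, though their charges differ. But that loss is more than the 89 mM of gas the solution holds at saturation, so if the gas is used along with the starting material it must keep crossing over, and I take this crossing as the rate-limiting step.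

At the high end I therefore carry one quantity: the supply rate, the mean of the two losses divided by the time, 3.73 mM min⁻¹. At the low end the line must stop, at the drain time, charge over supply rate, which is 268 min for 1.0 M. Tuesday's 160 min is less than that, so I stay on the line, and the line puts starting material at 85.1% in Wednesday's, 70.1% in Sunday's and 40.3% in Tuesday's.

Second isomer holds 73.9% of the products in the last readings of the two runs taken together, so with that reading as its share I reckon it at 44.1% in Tuesday's. The reckoned lines of starting material and second isomer cross at 154 min, and Tuesday's ends later than that, so I commit to second isomer there, narrowly.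

The forecast, on about 0.0045 M/min after a lag of about 8 min where my line has no lag, gives starting material at 85.5% in Wednesday's, starting material at 69% in Sunday's and second isomer at 43% in Tuesday's, “a close call”.

The flasks give starting material at 83.7% in Wednesday's and 67.3% in Sunday's, and in Tuesday's second isomer leads with 47.5% over starting material at 35.2%. Tuesday's has lost 0.648 M, where supply rate times time gives 0.597 M.

    starting material + partner → target (k = 0.529 M⁻¹ min⁻¹)
    starting material + partner → isomer of the product (k = 0.0179 M⁻¹ min⁻¹)
    starting material + partner → second isomer (k = 1.50 M⁻¹ min⁻¹)
    gas ⇌ partner, rate k4*(csat - [partner]) (kL = 0.0481 min⁻¹)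
    crystals ⇌ target, rate k5*(cs5 - [target]) while solid is left; crystals form when [target] > cs5 (solubility = 0.840 M, k = 0.327 min⁻¹)
    partner → decomposed reagent (k = 0.0145 min⁻¹)

Take the neighbour of Sunday's charged with 0.25 M and read at 80 min. Its drain time is 67.0 min, less than 80 min, so the line has it empty by then. The neighbour has lost 0.231 M, less than the 0.298 M of the line, so at this low end the loss has left the line. Second isomer leads there with 67.6%, and starting material stands at 7.79%.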